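## Analysis of the target

Target 35 is a germacrane-type sesquiterpenoid: a single ten-membered carbocycle whose C6 oxygen is acylated by (2R,3R)-2,3-epoxy-2-methylbutanoic acid 31. The ring carries an E-trisubstituted C1=C2 alkene conjugated to a C3 ketone, a second ketone at C8, and three stereocentres: C4 (R, isopropyl), C6 (R, acyloxy) and C7 (S, methyl carbinol). The side chain adds two more stereocentres, and because its carboxyl group and C3' methyl group are cis on the oxirane it derives from the Z acid 28. Along the zigzag backbone C5–C6–C7–C8 the C6–O and C7–OH bonds are syn, while C4 and C6 are 1,3-related, so both substituents can sit equatorially on a six-membered ring containing C4–C5–C6.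

The sensitive groups are the strained E-enone (E/Z drift, conjugate addition, transannular attack), C4 α to the C3 ketone, the C7/C8 α-ketol whose C6 oxygen is β to the C8 carbonyl, and the glycidic ester. The hard part is a ten-membered ring holding an E alkene, because end-to-end closure must pay both entropy and transannular strain and stereocontrol in so flexible a ring is poor.

The strategy rests on the path C7–C8–C9–C10–C1=C2: the alkene lies δ,ε to C7, so with C7 read as a carbonyl the ring is a cyclodec-5-enone. Reconnecting C2 to C7 then gives a cyclohexane (C2–C7) that bears vinyl on C7 and isopropenyl on C2.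

## Retrosynthetic reasoning

**35 ⇒ 34 ⇒ 33.** Both ketones are carried as carbinols until the end. This removes the enone, the α-ketol and the acidic C4–H from every earlier step. The last operations only have to strip two silyl ethers and oxidise C3–OH and C8–OH together.

**33 ⇒ 27 + 31.** The ester C–O bond is cut. In diol 27 only the secondary C6–OH can be acylated, because C7–OH is tertiary, so no extra protecting group is needed. The acid enters as a single enantiomer, which avoids a late epoxidation competing with C1=C2.

**31 ⇒ 30 ⇒ 29 ⇒ 28.** The carboxyl group is taken back to a primary alcohol so that the oxirane comes from reagent-controlled epoxidation of the Z-allylic alcohol 29. That alcohol is made by hydride reduction of 28. Syn oxygen transfer keeps the cis relation.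

**27 ⇒ 26 ⇒ 25 ⇒ 24 ⇒ 23.** At C7 the C–O bond is the one formed under stereocontrol, not the C–CH3 bond.
- In the conformation the ring inherits from its formation, the C7 trigonal plane stands upright, with one face turned to C1=C2 and the other outward.
- The C6 and C8 oxygens both sit on the outward side.
- The target needs the C7 oxygen outside and the methyl group where the old C2–C7 bond was.
- Direct addition of a methyl nucleophile to 23 would therefore have to come through the ring.
- Oxygen delivered from outside onto the exocyclic alkene of 25, guided by the free C6–OH, gives the right centre. Hydride then turns the oxirane CH2 into the methyl group.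

**23 ⇒ 22 ⇒ 21 ⇒ 20.** The C8–O bond is cut back to the sodium enolate 21 of ketone 20.
- Ketone 20 is isolated first. The alkene geometry can then be secured, and the hydride and crown ether of the ring expansion are gone before an oxidant is added.
- The C8 centre is temporary, so the forward reaction only has to be regioselective for C8 over C6.

**20 ⇒ 17 (key disconnection).** C9–C10 is cut and C2–C7 is reconnected. The medium ring becomes a cyclohexanol in which C3, C4 and C6 are ordinary ring stereocentres. The forward [3,3] shift must translate the trans-diequatorial vinyl/isopropenyl pair into the E alkene.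

**17 ⇒ 16.** The C7–C8 bond is cut, which corresponds to a vinyl nucleophile adding to a cyclohexanone along the equatorial trajectory.

**16 ⇒ 14 ⇒ 11 + 12.** The C2–C1 bond is cut. An all-equatorial array cannot come directly from a trans-diaxial epoxide opening.
- The oxirane is therefore placed across C7–C2 on the face of the isopropyl group. The diaxial rule then sends the isopropenyl group to C2.
- C2 is corrected afterwards next to the C7 ketone.
- Placing the oxygen bridge across C2–C3 instead would, by the same rule, send the nucleophile to C3.

**11 ⇒ 10 ⇒ 9 ⇒ 8.** C6 is set by hydride addition to the C6 ketone of 8, which gives an equatorial alcohol. Enolate oxidation next to C7 would offer no reliable facial bias. The new hydroxyl then directs the epoxidation.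

**8 ⇒ 7 ⇒ 6 ⇒ 5 ⇒ 4.** Enone 8 is enone 4 with the oxygen pattern shifted. Epoxidation anti to isopropyl fixes C3–O. Reductive transposition moves the alkene to C2=C7. Allylic oxidation then places the carbonyl at C6.

**4 ⇒ 3 ⇒ 1 + 2.** The cyclohexenone is opened at its alkene (aldol condensation) and at C4–C5 (Michael addition). C4 is thus set first, by catalyst control, from two bulk chemicals.

## Alternatives that were turned down

**Alternative 1:** The C3–C4 bond is cut, with the isopropyl group read as a hydrogenated isopropenyl group.
- *Forward key step.* A lithium amide deprotonates the thirteen-membered bis-allylic ether A1 at the C3 methylene next to oxygen. The carbanion bonds to C4 through a five-centre envelope, the far allylic C–O bond breaks, and the ring shrinks by three atoms to cyclodecenol A2.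
- *For it.* A thirteen-membered ether closes far more easily than a ten-membered carbocycle. The E alkene is brought in from open-chain chemistry. The C6–C8 triad is built in the open chain as an acetonide. On the security of C7 this plan is stronger than the chosen one, which must set C7 inside the medium ring.
- *Against it.* A1 has two nearly equivalent allylic O–CH2 sites, and deprotonation at the wrong one gives a different ring. A [1,2] shift can compete. The permanent C4 centre is fixed in a transannular transition state steered only by the remote acetonide. The isopropenyl group must later be hydrogenated beside the strained C1=C2 alkene.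
- *Comparison.* The chosen route sets C4 first by catalyst control and never touches it again. It also needs no alkene-selective hydrogenation.

**Alternative 2:** The allylic C10–C1 σ bond is cut.
- *Forward key step.* The terminal C9=C10 alkene of the acyclic iodo-diene A3 is hydroborated by a dialkylborane. Palladium(0) then joins C10 to the E-alkenyl iodide with retention to give A4.
- *For it.* The alkene geometry is secured before closure, the conditions are mild, and the stereotriad again comes from open-chain control. In functional-group tolerance and in the reliability of C7 this plan is as strong as or stronger than the chosen one.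
- *Against it.* This is an end-to-end closure of a ten-membered ring that contains a trans alkene. The palladacycle before reductive elimination already carries most of the transannular strain. Intermolecular coupling, protodeboronation and β-hydride loss are then the easier paths even at high dilution. The method is at its best for larger rings. A3, with five stereocentres and a trisubstituted iodide, costs about as many steps as 17.
- *Comparison.* The chosen strategy breaks an alkoxide-weakened σ bond inside a pre-organised bicyclic array, so neither entropy nor dilution matters.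

**Alternative 3:** The C2–C3 and C1–CH3 bonds are cut together.
- *Forward key step.* Nickel(0) couples the terminal alkyne and the aldehyde of ynal A5 to an oxanickelacycle. A methylzinc reagent transfers methyl to C1. Reductive elimination then gives allylic alcohol A6, and syn addition across the alkyne makes the alkene E.
- *For it.* Ring, alkene geometry and methyl group arise in one step, and both C3 epimers converge on the ketone. In bond economy at the closing event this plan is stronger than the chosen one.
- *Against it.* The closure must be endocyclic, with the terminal carbon bonding to the aldehyde. With terminal alkynes that regiochemistry depends on ligand and ring size. A trans alkene must form inside a ten-membered ring fused to the metallacycle. The aldehyde is α-branched by C4, so it is hindered and epimerisable. Direct methyl transfer to the aldehyde and alkyne oligomerisation compete at the dilution needed.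
- *Comparison.* The chosen step has close analogy for exactly this ring size and geometry, and it creates no permanent stereocentre under uncertain control.

Key step: step 13

Remark on numbering: target numbering C1–C10 is used for every intermediate (six-membered ring = C2–C7); α is the ring face carrying the C4 isopropyl group and β the opposite face.
Assumption: the temporary C8 carbinol centre is drawn as the 8S epimer expected from attack on the outer face, and enolate 21 with C6 and C9 trans as expected from loss of the outward C8–H; C8 is erased in step 25, so the other epimer or enolate geometry would serve equally.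

## Route

Step 1
Reactants: 1 3-methylbutanal; 2 methyl vinyl ketone
Product: 3 (R)-2-isopropyl-5-oxohexanal
Conditions: (R)-2-[methoxy(diphenyl)methyl]pyrrolidine (5 mol %), ethyl 3,4-dihydroxybenzoate (20 mol %), neat, 4 °C
Reagents that add atoms: none
Why: Enamine-catalysed asymmetric Michael addition of an aldehyde to an enone; the diphenyl(methoxy)methyl arm blocks one face of the E-enamine, so the (R)-catalyst should set C4 as R, while the catechol additive activates 2 by hydrogen bonding.

Step 2
Reactants: 3 (R)-2-isopropyl-5-oxohexanal
Product: 4 (R)-4-isopropylcyclohex-2-en-1-one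
Conditions: aq KOH (0.1 M), n-Bu4NOH (cat.), Et2O–THF, reflux
Reagents that add atoms: none
Why: Intramolecular aldol condensation of the methyl ketone onto the aldehyde; the dilute two-phase base should close the ring faster than the branched aldehyde enolises, so C4 is kept.

Step 3
Reactants: 4 (R)-4-isopropylcyclohex-2-en-1-one
Product: 5 (2R,3R,4R)-2,3-epoxy-4-isopropylcyclohexan-1-one (oxirane on the β face, trans to isopropyl)
Conditions: 30% H2O2, NaOH (cat.), MeOH, 0 °C
Reagents that add atoms: hydrogen peroxide, OO
Why: Weitz–Scheffer nucleophilic epoxidation; hydroperoxide adds to C3 anti to the neighbouring isopropyl group, which fixes the C3–O bond trans to C4.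

Step 4
Reactants: 5 (2R,3R,4R)-2,3-epoxy-4-isopropylcyclohexan-1-one
Product: 6 (1S,6R)-6-isopropylcyclohex-2-en-1-ol (C3–OH β, trans to isopropyl; alkene C2=C7)
Conditions: N2H4·H2O, AcOH (cat.), MeOH, 0 °C → rt
Reagents that add atoms: none
Why: Wharton transposition; condensation with hydrazine, epoxide opening and loss of dinitrogen move the alkene to C2=C7 and leave the oxygen on C3, whose C–O bond is never broken, so its configuration is retained.

Step 5
Reactants: 6 (1S,6R)-6-isopropylcyclohex-2-en-1-ol
Product: 7 tert-butyldimethylsilyl ether of 6
Conditions: TBSCl, imidazole, DMF, rt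
Reagents that add atoms: tert-butyldimethylsilyl chloride, CC(C)(C)[Si](C)(C)Cl
Why: Standard silylation of a secondary allylic alcohol; the TBS ether should survive the hydride, Grignard, potassium hydride and titanium steps and falls to fluoride at the end.

Step 6
Reactants: 7 tert-butyldimethylsilyl ether of 6
Product: 8 (4S,5R)-4-(tert-butyldimethylsilyloxy)-5-isopropylcyclohex-2-en-1-one (carbonyl at C6)
Conditions: Rh2(cap)4 (1 mol %), t-BuOOH (70% aq), K2CO3, CH2Cl2, rt
Reagents that add atoms: tert-butyl hydroperoxide, CC(C)(C)OO
Why: Dirhodium caprolactamate/hydroperoxide allylic oxidation of a cyclohexene to the enone; the C6 methylene is the only unhindered allylic C–H site, since C3–H is screened by OTBS and isopropyl, and peroxyl capture at the C6 end of the allyl radical avoids the flanked C2 end.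

Step 7
Reactants: 8 (4S,5R)-4-(tert-butyldimethylsilyloxy)-5-isopropylcyclohex-2-en-1-one
Product: 9 (1R,4S,5R)-4-(tert-butyldimethylsilyloxy)-5-isopropylcyclohex-2-en-1-ol (C6–OH α, cis to isopropyl)
Conditions: NaBH4, CeCl3·7H2O, MeOH, −78 → 0 °C
Reagents that add atoms: none
Why: Luche 1,2-reduction; axial hydride delivery to a 5-substituted cyclohexenone gives the pseudo-equatorial alcohol cis to the isopropyl group, which is the 6R centre of the target.

Step 8
Reactants: 9 (1R,4S,5R)-4-(tert-butyldimethylsilyloxy)-5-isopropylcyclohex-2-en-1-ol
Product: 10 (1R,2R,4R,5R,6R)-5-(tert-butyldimethylsilyloxy)-4-isopropyl-7-oxabicyclo[4.1.0]heptan-2-ol (C7–C2 oxirane α, cis to C6–OH)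
Conditions: mCPBA, NaHCO3, CH2Cl2, 0 °C
Reagents that add atoms: 3-chloroperoxybenzoic acid, OOC(=O)c1cccc(Cl)c1
Why: Henbest hydroxyl-directed epoxidation; hydrogen bonding to the α C6–OH and steric screening of the β face by C3–OTBS select the same (α) face.

Step 9
Reactants: 10 epoxy alcohol
Product: 11 4-methoxybenzyl ether of 10
Conditions: NaH, PMBCl, n-Bu4NI (cat.), THF–DMF, 0 °C → rt
Reagents that add atoms: 4-methoxybenzyl chloride, COc1ccc(CCl)cc1
Why: Williamson etherification; the alkoxide is cis to the oxirane and cannot reach its rear side, so Payne rearrangement is not available.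

Step 10
Reactants: 11 4-methoxybenzyl ether of 10; 12 2-bromopropene
Product: 14 cyclohexanol with C7–OH α-axial, C2-isopropenyl β-axial, C3–OTBS, C4-isopropyl and C6–OPMB equatorial, via isopropenylmagnesium bromide 13 (not isolated)
Conditions: 12, Mg, THF; then CuI (20 mol %), 11, THF, −30 → 0 °C; aq NH4Cl
Reagents that add atoms: none
Why: Copper-catalysed Grignard opening of an epoxide under the Fürst–Plattner rule; in the half-chair that keeps OPMB, OTBS and isopropyl equatorial, only β attack at C2 leads directly to a chair (trans-diaxial) product, and C2 is also the carbon remote from the cis OPMB group. This sets C2 (isopropenyl β) by inversion.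

Step 11
Reactants: 14 cyclohexanol
Product: 16 all-equatorial ketone (2S,3R,4R,6R)-2-isopropenyl-3-(tert-butyldimethylsilyloxy)-4-isopropyl-6-(4-methoxybenzyloxy)cyclohexanone (target numbering, C7 = carbonyl), via C2-axial ketone 15 (not isolated)
Conditions: (COCl)2, DMSO, CH2Cl2, −78 °C; Et3N, −78 → 0 °C; then DBU (0.3 equiv), 0 °C
Reagents that add atoms: none
Why: Swern oxidation followed in the same flask by amine-base epimerisation; C2–H of 15 is both α to the ketone and allylic and thus far more acidic than C6–H, and reprotonation at C2 places isopropenyl equatorial by relief of two syn-axial contacts. A(1,3) strain with the equatorial C3–OTBS disfavours drift of the isopropenyl alkene into conjugation.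

Step 12
Reactants: 16 all-equatorial ketone
Product: 17 (2S,3R,4R,6R,7S)-1-vinyl-2-isopropenylcyclohexanol with C3–OTBS, C4-isopropyl and C6–OPMB (vinyl, isopropenyl, OTBS, isopropyl and OPMB equatorial; OH axial)
Conditions: CeCl3 (anhydrous), vinylmagnesium bromide, THF, −78 °C; aq NH4Cl
Reagents that add atoms: vinylmagnesium bromide, C=C[Mg]Br
Why: Cerium-assisted Grignard 1,2-addition, which suppresses enolisation and β-elimination; attack along the equatorial trajectory, trans to the chelated C6–OPMB and clear of the axial C3 and C5 hydrogens, should give equatorial vinyl and axial OH, that is, vinyl trans to isopropenyl.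

Step 13
Reactants: 17 1-vinyl-2-isopropenylcyclohexanol
Product: 20 (3R,4R,6R,E)-3-(tert-butyldimethylsilyloxy)-4-isopropyl-6-(4-methoxybenzyloxy)-1-methylcyclodec-1-en-7-one (target numbering), via potassium alkoxide 18 (not isolated), via potassium enolate 19 (not isolated)
Conditions: KH, 18-crown-6, THF, 0 °C → rt; then AcOH in THF, −78 °C
Reagents that add atoms: none
Why: KH deprotonates 17 and the crown ether strips the cation, so the naked alkoxide 18 weakens the adjoining C2–C7 bond and the [3,3] shift (anionic oxy-Cope rearrangement) should run near room temperature. C9 bonds to C10 while C2–C7 breaks and the π bonds move to C1=C2 and C7=C8, giving enolate 19, whose formation makes the step irreversible. The closest known reaction type is the four-carbon expansion of trans-1-vinyl-2-alkenylcyclohexanols to (E)-cyclodec-5-enones. The ten-membered ring is not closed end to end: a decalin-like chair–chair array forms the outer C9–C10 bond and loses the inner bond, a 6 → 10 ring expansion. No new stereocentre is made; C2 and C7 are erased, C3, C4 and C6 are spectators, and the stereochemical output is the alkene geometry. The selectivity needed is chair over boat: with vinyl and isopropenyl both equatorial, the ring bonds C2–C3 and C7–C6 take equatorial sites of the chair, which places C3 and C10 trans about C1=C2 (E). The axial alkoxide is trans-1,3 to the equatorial C3–OTBS, so silyl migration should not compete. The cold acidic quench protonates C8 before proton exchange, and in the decalin-like perimeter conformation C6–H lies in the carbonyl plane, so C6 should hold.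

Step 14
Reactants: 20 cyclodecenone
Product: 22 (8S)-8-hydroxy derivative of 20, via sodium enolate 21 (not isolated)
Conditions: NaHMDS, THF, −78 °C; 2-(phenylsulfonyl)-3-phenyloxaziridine, −78 °C; aq NH4Cl
Reagents that add atoms: 2-(phenylsulfonyl)-3-phenyloxaziridine, O=S(=O)(N1OC1c1ccccc1)c1ccccc1
Why: Enolate hydroxylation with an N-sulfonyloxaziridine; the hindered amide takes the outward proton of the C8 methylene rather than the single C6–H, which lies in the carbonyl plane of the perimeter conformation next to OPMB, so sodium enolate 21 should form regioselectively. Sodium is chosen because its enolates take up oxygen faster than they add to the sulfonimine by-product, and neither crown ether nor excess hydride is present to consume the oxidant. The oxidant attacks the open outer face of 21 (8S, temporary).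

Step 15
Reactants: 22 α-hydroxy ketone
Product: 23 C8 tert-butyldimethylsilyl ether of 22
Conditions: TBSOTf, 2,6-lutidine, CH2Cl2, −78 → 0 °C
Reagents that add atoms: tert-butyldimethylsilyl triflate, CC(C)(C)[Si](C)(C)OS(=O)(=O)C(F)(F)F
Why: Silyl triflate/lutidine protection of a hindered α-hydroxy ketone under non-enolising conditions, so C6 and C8 are not disturbed.

Step 16
Reactants: 23 bis-silyl ketone
Product: 24 7-methylidene compound (C7=CH2 in place of C7=O)
Conditions: Cp2TiMe2, toluene, 70 °C, dark
Reagents that add atoms: dimethyltitanocene, C[Ti](C)(C1C=CC=C1)C1C=CC=C1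
Why: Petasis methylenation; the titanium methylidene is non-basic, so the two oxygenated α-centres are not epimerised, and silyl and PMB ethers are tolerated.

Step 17
Reactants: 24 7-methylidene compound
Product: 25 C6 allylic alcohol (PMB removed)
Conditions: DDQ, CH2Cl2–pH 7 buffer, 0 °C
Reagents that add atoms: none
Why: Oxidative PMB cleavage through the benzylic oxocarbenium ion, which the buffer hydrolyses; the silyl ethers and both alkenes should be inert at 0 °C.

Step 18
Reactants: 25 C6 allylic alcohol
Product: 26 (7S)-spiro-epoxide (oxirane C7–CH2, oxygen syn to C6–OH)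
Conditions: VO(acac)2 (5 mol %), t-BuOOH (decane), CH2Cl2, 0 °C → rt
Reagents that add atoms: tert-butyl hydroperoxide, CC(C)(C)OO
Why: Vanadium-catalysed hydroxyl-directed epoxidation; only the alkene allylic to the free C6–OH is activated, so C1=C2 is left alone. The C6–O bond stands on the outer face of the C7=CH2 plane, so directed delivery and peripheral attack coincide, and the A(1,2) model for 2-substituted allylic alcohols predicts the same sense (C7–O syn to C6–O, 7S).

Step 19
Reactants: 26 spiro-epoxide
Product: 27 (3R,4R,6R,7S,8S)-6,7-diol with C7 methyl group, C3–OTBS and C8–OTBS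
Conditions: LiAlH4, Et2O, 0 °C; Rochelle salt
Reagents that add atoms: none
Why: Hydride opening of a 2,2-disubstituted oxirane at its unsubstituted CH2 terminus (SN2); the CH2 becomes the C7 methyl group and the C7–O bond, hence the configuration, is untouched. Covalent aluminium alkoxides keep silyl migration slow.

Step 20
Reactants: 28 angelic acid
Product: 29 (Z)-2-methylbut-2-en-1-ol
Conditions: LiAlH4, Et2O, 0 °C
Reagents that add atoms: none
Why: Hydride reduction of the acid to the allylic alcohol; in ether at 0 °C neither conjugate reduction nor Z → E isomerisation is expected.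

Step 21
Reactants: 29 (Z)-2-methylbut-2-en-1-ol
Product: 30 [(2S,3R)-2,3-dimethyloxiran-2-yl]methanol
Conditions: Ti(Oi-Pr)4 (10 mol %), L-(+)-diethyl tartrate (12 mol %), t-BuOOH, 4 Å MS, CH2Cl2, −20 °C
Reagents that add atoms: tert-butyl hydroperoxide, CC(C)(C)OO
Why: Sharpless asymmetric epoxidation; by the empirical rule L-(+)-tartrate gives the (2S,3R)-epoxy alcohol from this Z-allylic alcohol, and syn oxygen transfer keeps CH2OH and the C3 methyl group cis.

Step 22
Reactants: 30 epoxy alcohol
Product: 31 (2R,3R)-2,3-dimethyloxirane-2-carboxylic acid
Conditions: RuCl3 (cat.), NaIO4, MeCN–EtOAc–H2O, 0 °C → rt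
Reagents that add atoms: water, O
Why: Catalytic ruthenium tetroxide oxidation of a primary epoxy alcohol to the glycidic acid through the aldehyde hydrate; no stereocentre is touched, and the C2 descriptor changes from S to R only through the priority rules.

Step 23
Reactants: 27 diol; 31 epoxy acid
Product: 33 C6 ester of 27 with 31, via mixed anhydride 32 (not isolated)
Conditions: 31, 2,4,6-trichlorobenzoyl chloride, Et3N, toluene, rt; then 27, DMAP, toluene, rt → 40 °C
Reagents that add atoms: none
Why: Yamaguchi esterification; DMAP transfers the less hindered acyl group of 32 to the secondary C6–OH, while the tertiary C7–OH is too hindered to react. Any minor enantiomer of 31 or of the ring would end up in a separable diastereomer.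

Step 24
Reactants: 33 ester
Product: 34 3,7,8-triol (both TBS groups removed)
Conditions: HF·pyridine, pyridine, THF, 0 °C → rt
Reagents that add atoms: none
Why: Fluoride cleavage of both secondary TBS ethers in a buffered, weakly acidic medium, which avoids base-induced acyl migration from C6 to the freed C8–OH and spares the electron-poor glycidic ester.

Step 25
Reactants: 34 triol
Product: 35 target CNP0389889.1
Conditions: Dess–Martin periodinane, NaHCO3, CH2Cl2, 0 °C → rt
Reagents that add atoms: none
Why: Dess–Martin oxidation of the allylic C3 carbinol and the C8 carbinol in one operation; the neutral buffered medium should spare C4 (now α to a ketone), the E-enone, the tertiary α-ketol and the epoxide, and the tertiary C7–OH cannot be oxidised.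

## Compound list

1 | 3-methylbutanal | CC(C)CC=O | starting material
2 | methyl vinyl ketone | CC(=O)C=C | starting material
3 | (R)-2-isopropyl-5-oxohexanal | O=C[C@@H](C(C)C)CCC(C)=O | intermediate
4 | (R)-4-isopropylcyclohex-2-en-1-one | O=C1C=C[C@@H](C(C)C)CC1 | intermediate
5 | (2R,3R,4R)-2,3-epoxy-4-isopropylcyclohexan-1-one | O=C1[C@@H]2O[C@@H]2[C@@H](C(C)C)CC1 | intermediate
6 | (1S,6R)-6-isopropylcyclohex-2-en-1-ol | C1=C[C@H](O)[C@@H](C(C)C)CC1 | intermediate
7 | TBS ether of 6 | C1=C[C@H](O[Si](C)(C)C(C)(C)C)[C@@H](C(C)C)CC1 | intermediate
8 | (4S,5R)-4-(TBSO)-5-isopropylcyclohex-2-en-1-one | O=C1C=C[C@H](O[Si](C)(C)C(C)(C)C)[C@@H](C(C)C)C1 | intermediate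
9 | (1R,4S,5R)-4-(TBSO)-5-isopropylcyclohex-2-en-1-ol | O[C@H]1C=C[C@H](O[Si](C)(C)C(C)(C)C)[C@@H](C(C)C)C1 | intermediate
10 | (1R,2R,4R,5R,6R)-5-(TBSO)-4-isopropyl-7-oxabicyclo[4.1.0]heptan-2-ol | O[C@H]1[C@H]2O[C@H]2[C@H](O[Si](C)(C)C(C)(C)C)[C@@H](C(C)C)C1 | intermediate
11 | PMB ether of 10 | COc1ccc(CO[C@H]2[C@H]3O[C@H]3[C@H](O[Si](C)(C)C(C)(C)C)[C@@H](C(C)C)C2)cc1 | intermediate
12 | 2-bromopropene | CC(Br)=C | starting material
13 | isopropenylmagnesium bromide | CC(=C)[Mg]Br | intermediate
14 | cyclohexanol, C7–OH α-axial, C2-isopropenyl β-axial | O[C@H]1[C@H](C(C)=C)[C@H](O[Si](C)(C)C(C)(C)C)[C@@H](C(C)C)C[C@H]1OCc2ccc(OC)cc2 | intermediate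
15 | C2-axial ketone (2R,3R,4R,6R) | O=C1[C@H](C(C)=C)[C@H](O[Si](C)(C)C(C)(C)C)[C@@H](C(C)C)C[C@H]1OCc2ccc(OC)cc2 | intermediate
16 | all-equatorial ketone (2S,3R,4R,6R) | O=C1[C@@H](C(C)=C)[C@H](O[Si](C)(C)C(C)(C)C)[C@@H](C(C)C)C[C@H]1OCc2ccc(OC)cc2 | intermediate
17 | all-equatorial 1-vinyl-2-isopropenylcyclohexanol (2S,3R,4R,6R,7S) | C=C[C@]1(O)[C@@H](C(C)=C)[C@H](O[Si](C)(C)C(C)(C)C)[C@@H](C(C)C)C[C@H]1OCc2ccc(OC)cc2 | intermediate
18 | potassium alkoxide of 17 | C=C[C@]1([O-])[C@@H](C(C)=C)[C@H](O[Si](C)(C)C(C)(C)C)[C@@H](C(C)C)C[C@H]1OCc2ccc(OC)cc2.[K+] | intermediate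
19 | potassium C7/C8 enolate (C6 and C9 trans) | C/C1=C\[C@H](O[Si](C)(C)C(C)(C)C)[C@@H](C(C)C)C[C@@H](OCc2ccc(OC)cc2)/C([O-])=C/CC1.[K+] | intermediate
20 | (E)-cyclodec-5-enone with C3–OTBS, C4-isopropyl, C6–OPMB | C/C1=C\[C@H](O[Si](C)(C)C(C)(C)C)[C@@H](C(C)C)C[C@@H](OCc2ccc(OC)cc2)C(=O)CCC1 | intermediate
21 | sodium C7/C8 enolate of 20 (C6 and C9 trans) | C/C1=C\[C@H](O[Si](C)(C)C(C)(C)C)[C@@H](C(C)C)C[C@@H](OCc2ccc(OC)cc2)/C([O-])=C/CC1.[Na+] | intermediate
22 | (8S)-8-hydroxy ketone | C/C1=C\[C@H](O[Si](C)(C)C(C)(C)C)[C@@H](C(C)C)C[C@@H](OCc2ccc(OC)cc2)C(=O)[C@@H](O)CC1 | intermediate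
23 | C8–OTBS ketone | C/C1=C\[C@H](O[Si](C)(C)C(C)(C)C)[C@@H](C(C)C)C[C@@H](OCc2ccc(OC)cc2)C(=O)[C@@H](O[Si](C)(C)C(C)(C)C)CC1 | intermediate
24 | 7-methylidene compound | C/C1=C\[C@H](O[Si](C)(C)C(C)(C)C)[C@@H](C(C)C)C[C@@H](OCc2ccc(OC)cc2)C(=C)[C@@H](O[Si](C)(C)C(C)(C)C)CC1 | intermediate
25 | C6 allylic alcohol | C/C1=C\[C@H](O[Si](C)(C)C(C)(C)C)[C@@H](C(C)C)C[C@@H](O)C(=C)[C@@H](O[Si](C)(C)C(C)(C)C)CC1 | intermediate
26 | (7S)-spiro-epoxide | C/C1=C\[C@H](O[Si](C)(C)C(C)(C)C)[C@@H](C(C)C)C[C@@H](O)[C@]2(OC2)[C@@H](O[Si](C)(C)C(C)(C)C)CC1 | intermediate
27 | 6,7-diol (3R,4R,6R,7S,8S) | C/C1=C\[C@H](O[Si](C)(C)C(C)(C)C)[C@@H](C(C)C)C[C@@H](O)[C@](C)(O)[C@@H](O[Si](C)(C)C(C)(C)C)CC1 | intermediate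
28 | angelic acid | C/C=C(/C)C(=O)O | starting material
29 | (Z)-2-methylbut-2-en-1-ol | C/C=C(/C)CO | intermediate
30 | [(2S,3R)-2,3-dimethyloxiran-2-yl]methanol | OC[C@]1(C)O[C@@H]1C | intermediate
31 | (2R,3R)-2,3-dimethyloxirane-2-carboxylic acid | OC(=O)[C@]1(C)O[C@@H]1C | intermediate
32 | mixed anhydride of 31 with 2,4,6-trichlorobenzoic acid | O=C(OC(=O)[C@]1(C)O[C@@H]1C)c2c(Cl)cc(Cl)cc2Cl | intermediate
33 | C6 epoxyangelate, C3 and C8 TBS ethers | C/C1=C\[C@H](O[Si](C)(C)C(C)(C)C)[C@@H](C(C)C)C[C@@H](OC(=O)[C@]2(C)O[C@@H]2C)[C@](C)(O)[C@@H](O[Si](C)(C)C(C)(C)C)CC1 | intermediate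
34 | 3,7,8-triol C6 epoxyangelate | C/C1=C\[C@H](O)[C@@H](C(C)C)C[C@@H](OC(=O)[C@]2(C)O[C@@H]2C)[C@](C)(O)[C@@H](O)CC1 | intermediate
35 | CNP0389889.1 | C/C1=C\C(=O)[C@@H](C(C)C)C[C@@H](OC(=O)[C@]2(C)O[C@@H]2C)[C@](C)(O)C(=O)CC1 | target

## Step count and least certain steps

Total: 25 steps. The longest linear sequence is 22 steps (steps 1–19 and 23–25). The side branch to acid 31 takes 3 steps (20–22).

**Step 13 (key step).**
- *Risk.* Heterolytic cleavage of the alkoxide-weakened C2–C7 bond could compete with the concerted shift, and recombination would blur the alkene geometry. Proton exchange between enolate and product could erode C6. The crowded isopropenyl terminus could slow the shift enough for decomposition to set in.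
- *Fallback.* It sets out from 17 and returns at 20. The alkoxide and enolate are avoided altogether by a palladium(II)-catalysed cyclisation-induced oxy-Cope rearrangement (PdCl2(PhCN)2, THF, rt). The metal activates the vinyl group, and the methyl-substituted alkene attacks it to form C9–C10 first through a tertiary cationic centre at C1. Fragmentation of C2–C7 with loss of the metal then leads to 20 under neutral conditions.

**Step 6.**
- *Risk.* Hydrogen abstraction could occur at the oxygenated C3 position. Oxygen capture could occur at the C2 end of the allyl radical. Over-oxidation is also possible.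
- *Fallback.* It sets out from 4 and returns at 8.
  - Condensation with tosylhydrazine gives the tosylhydrazone F1.
  - A Shapiro reaction (MeLi) gives (R)-5-isopropylcyclohexa-1,3-diene F2.
  - Singlet oxygen adds across C6 and C3 anti to the isopropyl group to give the endoperoxide F3.
  - A Kornblum–DeLaMare rearrangement with Et3N removes the less hindered C6–H to give the hydroxy enone F4.
  - Silylation as in step 5 returns 8.

**Step 10.**
- *Risk.* The oxirane is flanked by two ether-bearing carbons and may open slowly. That would leave room for halohydrin formation by magnesium halide or for attack at C7.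
- *Fallback.* It sets out from 11 and returns at 14.
  - The slimmer lithium trimethylsilylacetylide with BF3·OEt2 opens the oxirane under the same diaxial rule to give the silylalkynyl alcohol F5.
  - K2CO3 in MeOH gives the terminal alkyne F6.
  - Negishi carboalumination (Me3Al, Cp2ZrCl2) followed by protonolysis converts the ethynyl group into the isopropenyl group of 14.

**Step 11.**
- *Risk.* The base could also exchange C6–H, which would lose the 6R centre. The alkene could drift into conjugation, or the C3 silyloxy group could be lost by β-elimination.
- *Fallback.* It sets out from 15 (isolated after the Swern oxidation without DBU) and returns at 16. Soft enolisation with TMSOTf/Et3N gives the conjugated silyl dienol ether F7 regiospecifically on the C2 side. Cold protodesilylation (TBAF/AcOH, THF, −78 °C) protonates C2 kinetically from the axial β face. No free base is ever in contact with the ketone.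

**Step 16.**
- *Risk.* The carbonyl is flanked by two bulky ethers on its open face, so the titanium methylidene may fail to engage it at a temperature the substrate tolerates.
- *Fallback.* It sets out from 23 and returns at 24 by a Peterson olefination. The small nucleophile Me3SiCH2Li/CeCl3 (THF, −78 °C) adds to give the β-hydroxysilane F8, and either C7 epimer serves. KH-induced elimination then gives the exocyclic alkene.

**Step 18.**
- *Risk.* A ring conformation other than the expected one could turn the inner alkene face outward and reverse the facial sense. The C8–OTBS group could slow oxygen delivery until the allylic alcohol is oxidised instead.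
- *Fallback.* It sets out from 25 and returns at 27, replacing steps 18 and 19. A Mukaiyama hydration (Mn(dpm)3, PhSiH3, O2, i-PrOH, then P(OEt)3) transfers hydrogen to the terminal CH2, which reacts faster than the trisubstituted alkene. The tertiary C7 radical is then trapped by oxygen from the periphery.

## Further compounds

F0 | step 13 | none | none
F1 | step 6 | tosylhydrazone of 4 | Cc1ccc(cc1)S(=O)(=O)NN=C1C=C[C@@H](C(C)C)CC1
F2 | step 6 | (R)-5-isopropylcyclohexa-1,3-diene | C1=CC=C[C@@H](C(C)C)C1
F3 | step 6 | C3,C6-endoperoxide (peroxide bridge anti to isopropyl) | C1=C[C@@H]2OO[C@H]1C[C@@H]2C(C)C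
F4 | step 6 | (4S,5R)-4-hydroxy-5-isopropylcyclohex-2-en-1-one | O=C1C=C[C@H](O)[C@@H](C(C)C)C1
F5 | step 10 | C2-(trimethylsilylethynyl) analogue of 14 | O[C@H]1[C@H](C#C[Si](C)(C)C)[C@H](O[Si](C)(C)C(C)(C)C)[C@@H](C(C)C)C[C@H]1OCc2ccc(OC)cc2
F6 | step 10 | C2-ethynyl analogue of 14 | O[C@H]1[C@H](C#C)[C@H](O[Si](C)(C)C(C)(C)C)[C@@H](C(C)C)C[C@H]1OCc2ccc(OC)cc2
F7 | step 11 | C7-trimethylsilyl dienol ether (C7=C2) | C1(O[Si](C)(C)C)=C(C(C)=C)[C@H](O[Si](C)(C)C(C)(C)C)[C@@H](C(C)C)C[C@H]1OCc2ccc(OC)cc2
F8 | step 16 | C7 β-hydroxysilane (C7 epimers both serve) | C/C1=C\[C@H](O[Si](C)(C)C(C)(C)C)[C@@H](C(C)C)C[C@@H](OCc2ccc(OC)cc2)C(O)(C[Si](C)(C)C)[C@@H](O[Si](C)(C)C(C)(C)C)CC1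
F0 | step 18 | none | none
A1 | alternative 1 | thirteen-membered (E,E)-bis-allylic ether | C/C1=C\COC/C(C)=C/C[C@H]2OC(C)(C)O[C@]2(C)[C@@H](O[Si](C)(C)C(C)(C)C)CC1
A2 | alternative 1 | ten-membered C3 allylic alcohol with C4 isopropenyl group | C/C1=C\[C@H](O)[C@@H](C(C)=C)C[C@H]2OC(C)(C)O[C@]2(C)[C@@H](O[Si](C)(C)C(C)(C)C)CC1
A3 | alternative 2 | acyclic (E)-alkenyl iodide with terminal C9=C10 alkene | C/C(I)=C\[C@H](O[Si](C)(C)C(C)(C)C)[C@@H](C(C)C)C[C@H]1OC(C)(C)O[C@]1(C)[C@@H](O[Si](C)(C)C(C)(C)C)C=C
A4 | alternative 2 | protected (E)-cyclodecene core | C/C1=C\[C@H](O[Si](C)(C)C(C)(C)C)[C@@H](C(C)C)C[C@H]2OC(C)(C)O[C@]2(C)[C@@H](O[Si](C)(C)C(C)(C)C)CC1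
A5 | alternative 3 | acyclic ynal (C3 aldehyde, terminal C1≡C2 alkyne) | O=C[C@@H](C(C)C)C[C@H]1OC(C)(C)O[C@]1(C)[C@@H](O[Si](C)(C)C(C)(C)C)CCC#C
A6 | alternative 3 | ten-membered (E)-allylic alcohol | C/C1=C\[C@H](O)[C@@H](C(C)C)C[C@H]2OC(C)(C)O[C@]2(C)[C@@H](O[Si](C)(C)C(C)(C)C)CC1
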